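**Assumptions (one line each):** the target is taken exactly as the given SMILES, which in 1H‑indene numbering is (1R,3aR,4R,5S,7aS) with a trans ring fusion. The facial sense of the chiral Rh catalyst in Step 15 is assigned by analogy, so the ligand enantiomer is the one that gives 6R. This route is a paper design; nothing in it has been run.

## Retrosynthetic overview

1. Spiculoic acid B ⇐ its 2‑(trimethylsilyl)ethyl (TMSE) ester; the C3 ethyl and the cyclopentene C2=C3 come from a kinetic enol triflate of a trans‑hydrindan‑3‑one by Fe‑catalysed ethylation.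
2. Both rings form in one intramolecular Diels–Alder (IMDA) of a linear (6R)‑tetraene keto ester: the cyclohexene by [4+2], the five‑membered ring as the tether; this sets C3a, C4, C5 and C7a.
3. The single stereocentre of that tetraene is set by the proposed new step: a site‑ and enantioselective Rh/chiral‑diene 1,4‑alkenylation joining a trienyl boronate to a cross‑conjugated dienone.
4. Trienyl boronate ⇐ (E)‑2‑ethyl‑3‑iodoacrylic acid by iterative Wittig/HWE; dienone ⇐ (E)‑3‑iodo‑2‑methylacrylate + crotonaldehyde (Nozaki–Hiyama–Kishi, oxidation); both iodoacrylic acids ⇐ alkylmalonate + CHI3.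

## Route

### Part A – trienyl boronate

**Step 1**
Reactants: 1 diethyl 2‑ethylmalonate
Product: 2 diethyl 2‑(diiodomethyl)‑2‑ethylmalonate
Conditions: NaH, Et2O, reflux; then CHI3, reflux
Reagents that add atoms: iodoform, IC(I)I
Why: C‑alkylation of the malonate anion with iodoform (diiodocarbene capture) installs the CHI2 carbon that becomes C7a; no stereocentre.

**Step 2**
Reactants: 2 diethyl 2‑(diiodomethyl)‑2‑ethylmalonate
Product: 3 (E)‑2‑ethyl‑3‑iodoacrylic acid
Conditions: KOH, EtOH/H2O, reflux; then aq HCl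
Reagents that add atoms: potassium hydroxide/water, [K+].[OH-] and O
Why: Saponification followed by decarboxylative elimination of iodide gives the thermodynamically favoured E β‑iodoacrylic acid (I trans to CO2H).

**Step 3**
Reactants: 3 (E)‑2‑ethyl‑3‑iodoacrylic acid
Product: 4 (E)‑2‑ethyl‑3‑iodoprop‑2‑en‑1‑ol
Conditions: LiAlH4, Et2O, 0 °C to rt
Reagents that add atoms: none
Why: Hydride reduction of the acid to the allylic alcohol; the vinyl C–I bond and alkene geometry are retained.

**Step 4**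
Reactants: 4 (E)‑2‑ethyl‑3‑iodoprop‑2‑en‑1‑ol
Product: 5 (E)‑2‑ethyl‑3‑iodoprop‑2‑enal
Conditions: MnO2, CH2Cl2, rt
Reagents that add atoms: none
Why: Chemoselective allylic oxidation with MnO2, without E/Z erosion.

**Step 5**
Reactants: 5 (E)‑2‑ethyl‑3‑iodoprop‑2‑enal; 6 ethyl 2‑(triphenylphosphoranylidene)butanoate
Product: 7 ethyl (2E,4E)‑2,4‑diethyl‑5‑iodopenta‑2,4‑dienoate
Conditions: toluene, 90 °C
Reagents that add atoms: none (6 is a listed reactant)
Why: Wittig olefination with a stabilised α‑ethyl ylide gives the E trisubstituted enoate (ester trans to the chain).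

**Step 6**
Reactants: 7 ethyl (2E,4E)‑2,4‑diethyl‑5‑iodopenta‑2,4‑dienoate
Product: 8 (2E,4E)‑2,4‑diethyl‑5‑iodopenta‑2,4‑dien‑1‑ol
Conditions: DIBAL‑H, CH2Cl2, −78 °C
Reagents that add atoms: none
Why: 1,2‑Reduction of the conjugated ester to the allylic alcohol; the vinyl iodide is inert to DIBAL at −78 °C.

**Step 7**
Reactants: 8 (2E,4E)‑2,4‑diethyl‑5‑iodopenta‑2,4‑dien‑1‑ol
Product: 9 (2E,4E)‑2,4‑diethyl‑5‑iodopenta‑2,4‑dienal
Conditions: MnO2, CH2Cl2, rt
Reagents that add atoms: none
Why: Allylic oxidation with MnO2 to the dienal.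

**Step 8**
Reactants: 9 (2E,4E)‑2,4‑diethyl‑5‑iodopenta‑2,4‑dienal; 10 diethyl benzylphosphonate
Product: 11 [(1E,3E,5E)‑3,5‑diethyl‑6‑iodohexa‑1,3,5‑trien‑1‑yl]benzene
Conditions: NaH, THF, 0 °C; then 9, 0 °C to rt
Reagents that add atoms: none (10 is a listed reactant)
Why: Horner–Wadsworth–Emmons reaction of the benzylphosphonate anion gives the E styryl alkene; the vinyl iodide cannot undergo β‑elimination because C2 carries no hydrogen.

**Step 9**
Reactants: 11 [(1E,3E,5E)‑3,5‑diethyl‑6‑iodohexa‑1,3,5‑trien‑1‑yl]benzene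
Product: 12 2‑[(1E,3E,5E)‑2,4‑diethyl‑6‑phenylhexa‑1,3,5‑trien‑1‑yl]‑4,4,5,5‑tetramethyl‑1,3,2‑dioxaborolane
Conditions: t‑BuLi (2.1 equiv), Et2O, −78 °C; then i‑PrOBpin, −78 °C to rt
Reagents that add atoms: 2‑isopropoxy‑4,4,5,5‑tetramethyl‑1,3,2‑dioxaborolane, CC(C)OB1OC(C)(C)C(C)(C)O1
Why: Li–I exchange and borate trapping both proceed with retention of alkene geometry (alkenyllithium borylation).

### Part B – cross‑conjugated dienone

**Step 10**
Reactants: 13 diethyl 2‑methylmalonate
Product: 14 diethyl 2‑(diiodomethyl)‑2‑methylmalonate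
Conditions: NaH, Et2O, reflux; then CHI3, reflux
Reagents that add atoms: iodoform, IC(I)I
Why: Same malonate/iodoform alkylation as Step 1; this carbon becomes C3a.

**Step 11**
Reactants: 14 diethyl 2‑(diiodomethyl)‑2‑methylmalonate
Product: 15 (E)‑3‑iodo‑2‑methylacrylic acid
Conditions: KOH, EtOH/H2O, reflux; then aq HCl
Reagents that add atoms: potassium hydroxide/water, [K+].[OH-] and O
Why: Saponification and decarboxylative elimination give the E iodoacrylic acid, fixing the dienophile geometry (CO2R trans to the future ketone).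

**Step 12**
Reactants: 15 (E)‑3‑iodo‑2‑methylacrylic acid
Product: 16 2‑(trimethylsilyl)ethyl (E)‑3‑iodo‑2‑methylacrylate
Conditions: TMSCH2CH2OH, DCC, DMAP (cat.), CH2Cl2, 0 °C to rt
Reagents that add atoms: 2‑(trimethylsilyl)ethanol, C[Si](C)(C)CCO
Why: Steglich esterification; the TMSE ester is chosen because it can be removed by fluoride from the doubly neopentyl position where saponification would fail.

**Step 13**
Reactants: 16 2‑(trimethylsilyl)ethyl (E)‑3‑iodo‑2‑methylacrylate; 17 (E)‑crotonaldehyde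
Product: 18 2‑(trimethylsilyl)ethyl (2E,5E)‑4‑hydroxy‑2‑methylhepta‑2,5‑dienoate (racemic at C4)
Conditions: CrCl2 (4 equiv), NiCl2 (1 mol%), DMSO, rt
Reagents that add atoms: none (17 is a listed reactant)
Why: Nozaki–Hiyama–Kishi coupling; the alkenylchromium adds 1,2 to the enal with retention of vinyl geometry and tolerates the ester (the C4 carbinol is oxidised next, so its configuration is irrelevant).

**Step 14**
Reactants: 18 2‑(trimethylsilyl)ethyl (2E,5E)‑4‑hydroxy‑2‑methylhepta‑2,5‑dienoate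
Product: 19 2‑(trimethylsilyl)ethyl (2E,5E)‑2‑methyl‑4‑oxohepta‑2,5‑dienoate
Conditions: Dess–Martin periodinane, NaHCO3, CH2Cl2, 0 °C (use directly)
Reagents that add atoms: none
Why: Mild buffered oxidation of the bis‑allylic alcohol to the cross‑conjugated dienone without alkene isomerisation.

### Part C – union, cyclisation, endgame

**Step 15 (proposed new step)**
Reactants: 12 trienyl pinacol boronate (1.5 equiv); 19 cross‑conjugated dienone
Product: 20 2‑(trimethylsilyl)ethyl (2E,6R,7E,9E,11E)‑8,10‑diethyl‑2,6‑dimethyl‑4‑oxo‑12‑phenyldodeca‑2,7,9,11‑tetraenoate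
Conditions: [RhCl(C2H4)2]2 (2.5 mol%), chiral diene (S,S)‑Ph‑bod* (5.5 mol%; enantiomer chosen for Cβ Re‑face delivery), KOH (0.2 equiv), dioxane/H2O 10:1, 30 °C
Reagents that add atoms: none (C5–H comes from water)
Why: Proposed new method: a site‑ and enantioselective Rh(I)/chiral‑diene conjugate alkenylation of an unsymmetrical divinyl ketone with a conjugated trienyl boronate. B→Rh transmetalation and insertion keep the trienyl geometry; the alkenyl–Rh should insert only into the 1,2‑disubstituted crotonyl C5=C6, because the other alkene is α‑branched towards the ester and β,β‑disubstituted towards the ketone, a substitution pattern Rh–diene catalysts barely accept; the diene pocket selects the Re face of C6 to set 6R (the only stereocentre, which later controls four more), and water protonates the oxa‑π‑allyl rhodium at C5. The closest known reaction type is the Hayashi–Miyaura asymmetric 1,4‑addition of alkenylboron reagents to simple acyclic enones; neither site discrimination between two enone arms nor transfer of a polyenyl group has been shown.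

**Step 16**
Reactants: 20 (6R)‑tetraene keto ester
Product: 21 2‑(trimethylsilyl)ethyl (1R,3aS,4R,5S,7aS)‑5,7‑diethyl‑1,4‑dimethyl‑3‑oxo‑5‑[(E)‑2‑phenylethenyl]‑2,3,3a,4,5,7a‑hexahydro‑1H‑indene‑4‑carboxylate (trans‑fused; same spatial arrangement as the target)
Conditions: toluene (0.01 M), BHT (cat.), 100 °C
Reagents that add atoms: none
Why: Thermal type‑1 intramolecular Diels–Alder reaction of a 1,3,8‑nonatriene: the ester‑endo/tether‑exo transition state gives the trans fusion (C3a, C7a); the E,E‑diene and E‑dienophile geometries set the vicinal quaternary C5 and C4; and C6–H eclipses the diene to avoid A(1,3) strain with the C8 ethyl, so the dienophile adds anti to the C6 methyl (C1‑Me cis to C7a‑H).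

**Step 17**
Reactants: 21 trans‑hydrindan‑3‑one TMSE ester
Product: 22 2‑(trimethylsilyl)ethyl (1S,3aS,4R,5S,7aS)‑5,7‑diethyl‑1,4‑dimethyl‑5‑[(E)‑2‑phenylethenyl]‑3‑{[(trifluoromethyl)sulfonyl]oxy}‑3a,4,5,7a‑tetrahydro‑1H‑indene‑4‑carboxylate (descriptor changes at C1 and C3a are CIP only)
Conditions: KHMDS, THF, −78 °C; then PhNTf2, −78 to 0 °C
Reagents that add atoms: N‑phenyl‑bis(trifluoromethanesulfonimide), O=S(=O)(N(c1ccccc1)S(=O)(=O)C(F)(F)F)C(F)(F)F
Why: Kinetic enolisation occurs at the accessible C2 methylene rather than the hindered C3a–H next to the quaternary C4, so the enol triflate places the double bond at C2=C3 without touching the ring fusion; the ester has no α‑H.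

**Step 18**
Reactants: 22 enol triflate
Product: 23 2‑(trimethylsilyl)ethyl (1R,3aR,4R,5S,7aS)‑3,5,7‑triethyl‑1,4‑dimethyl‑5‑[(E)‑2‑phenylethenyl]‑3a,4,5,7a‑tetrahydro‑1H‑indene‑4‑carboxylate
Conditions: EtMgBr, Fe(acac)3 (5 mol%), THF/NMP, −30 °C
Reagents that add atoms: ethylmagnesium bromide, CC[Mg]Br
Why: Iron‑catalysed Kumada‑type coupling of an alkenyl triflate with an alkyl Grignard is fast at low temperature, avoids β‑hydride problems and spares the hindered ester and the other alkenes.

**Step 19**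
Reactants: 23 spiculoic acid B TMSE ester
Product: 24 spiculoic acid B, (1R,3aR,4R,5S,7aS)‑3,5,7‑triethyl‑1,4‑dimethyl‑5‑[(E)‑2‑phenylethenyl]‑3a,4,5,7a‑tetrahydro‑1H‑indene‑4‑carboxylic acid
Conditions: TBAF, THF, rt; pH 5 buffer work‑up
Reagents that add atoms: none
Why: Fluoride‑induced β‑elimination of the TMSE group (loss of ethylene and Me3SiF) frees the acid without attack at the hindered carbonyl and without strong acid, which could lactonise onto the alkenes.

## Compound list

1 | diethyl 2‑ethylmalonate | CCOC(=O)C(CC)C(=O)OCC | starting material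
2 | diethyl 2‑(diiodomethyl)‑2‑ethylmalonate | CCOC(=O)C(CC)(C(I)I)C(=O)OCC | intermediate
3 | (E)‑2‑ethyl‑3‑iodoacrylic acid | CC/C(=C\I)C(=O)O | intermediate
4 | (E)‑2‑ethyl‑3‑iodoprop‑2‑en‑1‑ol | CC/C(=C\I)CO | intermediate
5 | (E)‑2‑ethyl‑3‑iodoprop‑2‑enal | CC/C(=C\I)C=O | intermediate
6 | ethyl 2‑(triphenylphosphoranylidene)butanoate | CCOC(=O)C(CC)=P(c1ccccc1)(c1ccccc1)c1ccccc1 | starting material
7 | ethyl (2E,4E)‑2,4‑diethyl‑5‑iodopenta‑2,4‑dienoate | CCOC(=O)/C(CC)=C/C(CC)=C/I | intermediate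
8 | (2E,4E)‑2,4‑diethyl‑5‑iodopenta‑2,4‑dien‑1‑ol | OC/C(CC)=C/C(CC)=C/I | intermediate
9 | (2E,4E)‑2,4‑diethyl‑5‑iodopenta‑2,4‑dienal | O=C/C(CC)=C/C(CC)=C/I | intermediate
10 | diethyl benzylphosphonate | CCOP(=O)(Cc1ccccc1)OCC | starting material
11 | [(1E,3E,5E)‑3,5‑diethyl‑6‑iodohexa‑1,3,5‑trien‑1‑yl]benzene | I/C=C(CC)/C=C(CC)/C=C/c1ccccc1 | intermediate
12 | 2‑[(1E,3E,5E)‑2,4‑diethyl‑6‑phenylhexa‑1,3,5‑trien‑1‑yl]‑4,4,5,5‑tetramethyl‑1,3,2‑dioxaborolane | CC1(C)OB(/C=C(CC)/C=C(CC)/C=C/c2ccccc2)OC1(C)C | intermediate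
13 | diethyl 2‑methylmalonate | CCOC(=O)C(C)C(=O)OCC | starting material
14 | diethyl 2‑(diiodomethyl)‑2‑methylmalonate | CCOC(=O)C(C)(C(I)I)C(=O)OCC | intermediate
15 | (E)‑3‑iodo‑2‑methylacrylic acid | C/C(=C\I)C(=O)O | intermediate
16 | 2‑(trimethylsilyl)ethyl (E)‑3‑iodo‑2‑methylacrylate | C/C(=C\I)C(=O)OCC[Si](C)(C)C | intermediate
17 | (E)‑crotonaldehyde | C/C=C/C=O | starting material
18 | 2‑(trimethylsilyl)ethyl (2E,5E)‑4‑hydroxy‑2‑methylhepta‑2,5‑dienoate (racemic) | C/C=C/C(O)/C=C(\C)C(=O)OCC[Si](C)(C)C | intermediate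
19 | 2‑(trimethylsilyl)ethyl (2E,5E)‑2‑methyl‑4‑oxohepta‑2,5‑dienoate | C/C=C/C(=O)/C=C(\C)C(=O)OCC[Si](C)(C)C | intermediate
20 | 2‑(trimethylsilyl)ethyl (2E,6R,7E,9E,11E)‑8,10‑diethyl‑2,6‑dimethyl‑4‑oxo‑12‑phenyldodeca‑2,7,9,11‑tetraenoate | C[C@H](CC(=O)/C=C(\C)C(=O)OCC[Si](C)(C)C)/C=C(CC)/C=C(CC)/C=C/c1ccccc1 | intermediate
21 | TMSE (1R,3aS,4R,5S,7aS)‑5,7‑diethyl‑1,4‑dimethyl‑3‑oxo‑5‑[(E)‑styryl]‑2,3,3a,4,5,7a‑hexahydro‑1H‑indene‑4‑carboxylate | CCC1=C[C@@](/C=C/c2ccccc2)(CC)[C@](C)(C(=O)OCC[Si](C)(C)C)[C@H]2C(=O)C[C@@H](C)[C@H]12 | intermediate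
22 | TMSE (1S,3aS,4R,5S,7aS)‑5,7‑diethyl‑1,4‑dimethyl‑5‑[(E)‑styryl]‑3‑(triflyloxy)‑3a,4,5,7a‑tetrahydro‑1H‑indene‑4‑carboxylate | CCC1=C[C@@](/C=C/c2ccccc2)(CC)[C@](C)(C(=O)OCC[Si](C)(C)C)[C@H]2C(OS(=O)(=O)C(F)(F)F)=C[C@@H](C)[C@H]12 | intermediate
23 | TMSE (1R,3aR,4R,5S,7aS)‑3,5,7‑triethyl‑1,4‑dimethyl‑5‑[(E)‑styryl]‑3a,4,5,7a‑tetrahydro‑1H‑indene‑4‑carboxylate | CCC1=C[C@@](/C=C/c2ccccc2)(CC)[C@](C)(C(=O)OCC[Si](C)(C)C)[C@H]2C(CC)=C[C@@H](C)[C@H]12 | intermediate
24 | spiculoic acid B, (1R,3aR,4R,5S,7aS)‑3,5,7‑triethyl‑1,4‑dimethyl‑5‑[(E)‑2‑phenylethenyl]‑3a,4,5,7a‑tetrahydro‑1H‑indene‑4‑carboxylic acid | CCC1=C[C@@](/C=C/c2ccccc2)(CC)[C@](C)(C(=O)O)[C@H]2C(CC)=C[C@@H](C)[C@H]12 | target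

## Totals and main risks

- **Total step count:** 19
- **Longest linear sequence:** 14 (Steps 1–9, then 15–19)

**Three steps most likely to fail, with fallbacks**

1. **Step 15 (proposed new Rh alkenylation).** Risks are addition at the wrong alkene, low ee, or base sensitivity of dienone 19. Fallback with known chemistry, building the stereocentre before the triene:
   - Ru–BINAP hydrogenation of α‑methylene‑γ‑butyrolactone to (R)‑α‑methyl‑γ‑butyrolactone, then DIBAL to the lactol.
   - Wittig with 6, DIBAL, MnO2; repeat once; then HWE with 10 to give the trienyl alcohol.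
   - Oxidise the primary alcohol to the (R)‑β‑methyl aldehyde, couple with 16 (Nozaki–Hiyama–Kishi) and oxidise with Dess–Martin periodinane to reach 20.

2. **Step 16 (IMDA).** The tether ketone may erode the trans (ester‑endo) selectivity or give cis‑fused product. Fallback: remove the tether carbonyl before cyclisation. Reduce the C4 ketone of 20 with a CBS catalyst to the matched allylic alcohol, protect as the TBS ether, and run the IMDA with only terminal ester activation and an sp3 tether. Then desilylate with HF·pyridine and oxidise to 21.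

3. **Step 17 (kinetic enol triflate).** Risks are enolisation towards C3a or epimerisation of the trans fusion. Fallback: a Shapiro route in place of triflate and cross‑coupling. Convert 21 to its 2,4,6‑triisopropylbenzenesulfonyl hydrazone, treat with n‑BuLi to form the C3 vinyllithium regiospecifically on the CH2 side, transmetalate to the cuprate and alkylate with EtI to give 23 directly.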